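**Retrosynthetic overview**
1. The C15–O ester is made last, from allylic alcohol 17 and (Z)-p-coumaric acid 22; the α-methylene ester of 17 comes from a malonate on C7, which serves as a masked acrylate.
2. Both rings come from the acyclic dialdehyde 11 in one operation: hydrogen-atom transfer to the C1=C10 alkene, addition of the C10 radical to C5 (ring B), crossover to the C4 enolate, and aldol condensation onto the C3 aldehyde (ring A).
3. Enabling feature: C10, the methyl-bearing quaternary ring-fusion carbon, is a tertiary radical position; C5 and C4 are β and α to the C15 carbonyl, and C3=C4–C15 is the dehydrated aldol of a C15 enal enolate with a C3 aldehyde.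
4. Dialdehyde 11 comes from hex-5-en-2-one by Wittig reaction (C1–C3), cross-metathesis (C5, C6), organocatalytic malonate addition (sets C7, its only stereocentre) and a second Wittig reaction (C4, C15).
5. Ring order: ring B, then ring A, both in step 6; no ring of the target exists before that step.

Key step: step 6

Remark: eudesmane numbering is used (ring A = C1–C5, C10; ring B = C5–C10; C14 = methyl on C10; C15 = oxygenated carbon on C4; C11–C13 = side chain on C7). The C1=C10 alkene made in step 1 is carried as an E/Z mixture, because both isomers give the same C10 radical in step 6.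

**Step 1**
Reactants: 1 hex-5-en-2-one; 2 [2-(1,3-dioxolan-2-yl)ethyl]triphenylphosphonium bromide
Product: 4 2-(3-methylhepta-2,6-dien-1-yl)-1,3-dioxolane (E/Z mixture), via ylide 3 (not isolated)
Conditions: 2 (1.3 equiv), KN(SiMe3)2 (1.25 equiv), THF, 0 °C; then 1, 0 °C to rt
Reagents that add atoms: none
Why: Wittig olefination of the methyl ketone with a non-stabilised ylide attaches C1–C3 (C3 as a dioxolane) to C10; no stereocentre is formed and the alkene geometry is irrelevant.

**Step 2**
Reactants: 4 2-(3-methylhepta-2,6-dien-1-yl)-1,3-dioxolane; 5 (E)-but-2-enal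
Product: 6 (2E)-8-(1,3-dioxolan-2-yl)-6-methylocta-2,6-dienal (6E/6Z mixture)
Conditions: 5 (5 equiv), second-generation Hoveyda–Grubbs catalyst RuCl2(H2IMes)(=CH–C6H4–2-O-i-Pr) (3 mol%), CH2Cl2, 40 °C
Reagents that add atoms: none
Why: Olefin cross-metathesis of the terminal alkene with excess crotonaldehyde should give the E-enal under thermodynamic control, while the trisubstituted alkene is too hindered to react.

**Step 3**
Reactants: 6 (2E)-8-(1,3-dioxolan-2-yl)-6-methylocta-2,6-dienal; 7 dimethyl malonate
Product: 8 dimethyl 2-[(3R)-8-(1,3-dioxolan-2-yl)-6-methyl-1-oxooct-6-en-3-yl]propanedioate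
Conditions: 7 (1.5 equiv), (S)-2-{bis[3,5-bis(trifluoromethyl)phenyl](trimethylsilyloxy)methyl}pyrrolidine (10 mol%), EtOH, 0 °C
Reagents that add atoms: none
Why: Iminium-ion organocatalysed Michael addition: the diaryl(silyloxy)methyl group of the (S)-catalyst shields one face of the E, s-trans iminium ion, so malonate adds to the open face of the β-carbon and sets C7 as R; the malonate is also the masked acrylate.

**Step 4**
Reactants: 8 dimethyl 2-[(3R)-8-(1,3-dioxolan-2-yl)-6-methyl-1-oxooct-6-en-3-yl]propanedioate; 9 (triphenylphosphoranylidene)acetaldehyde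
Product: 10 dimethyl 2-[(2E,5R)-10-(1,3-dioxolan-2-yl)-8-methyl-1-oxodeca-2,8-dien-5-yl]propanedioate
Conditions: 9 (1.2 equiv), toluene, 70 °C
Reagents that add atoms: none
Why: Wittig reaction with the stabilised formyl ylide extends the aldehyde by C4 and C15 to the E-enal; the weakly basic ylide should not touch the malonate C–H, and C7 is not epimerisable.

**Step 5**
Reactants: 10 dimethyl 2-[(2E,5R)-10-(1,3-dioxolan-2-yl)-8-methyl-1-oxodeca-2,8-dien-5-yl]propanedioate
Product: 11 dimethyl 2-[(2E,5R)-8-methyl-1,11-dioxoundeca-2,8-dien-5-yl]propanedioate (8E/8Z mixture)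
Conditions: 1 M aq. HCl, THF, rt
Reagents that add atoms: water, O
Why: Acid-catalysed acetal hydrolysis frees the C3 aldehyde; the esters, the enal and the isolated alkene should tolerate dilute acid, and no stereocentre is touched.

**Step 6**
Reactants: 11 dimethyl 2-[(2E,5R)-8-methyl-1,11-dioxoundeca-2,8-dien-5-yl]propanedioate
Product: 13 dimethyl 2-[15-oxo-eudesm-3-en-7-yl]malonate lacking C12 and C13 (trans-fused octalin enal; 5α-H, 10β-CH3, 7β-malonyl, configuration as in the target), via aldol 12 (not isolated)
Conditions: Fe(acac)3 (30 mol%), PhSiH2(O-i-Pr) (2.5 equiv), THF/i-PrOH (10:1), 0.01 M, rt; then p-TsOH·H2O (20 mol%), 40 °C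
Reagents that add atoms: none
Why: Markovnikov hydrogen-atom transfer from an iron hydride (trivalent iron, formed from Fe(acac)3 and the silane) puts H on C1 and gives the tertiary C10 radical from either alkene isomer; the radical adds to C5, the β-carbon of the enal, the C4 radical is reduced by divalent iron to an enolate that exists only at C4, this adds to the C3 aldehyde, and acid dehydrates aldol 12 to the C3=C4–C15 enal. The closest known reaction types are the iron-hydride Giese cyclisation and the HAT-initiated radical–polar crossover annulation (radical conjugate addition followed by aldol closure). Ring B closes 6-exo-trig through a chair-like transition state; ring A closes as a 6-(enolexo)-exo-trig aldol between two equatorial arms. C5 is controlled by C7: the C7 malonate and the enal arm both sit equatorial, which gives the cis-1,3 relation; C10 is set in the same transition state, with methyl axial and the longer 3-oxopropyl arm equatorial, which gives the trans ring fusion. The step needs hydrogen-atom transfer to the electron-rich alkene and not to the enal (no other unactivated alkene is present, the acrylate being masked), aldol closure faster than protonation of the enolate (six-membered intramolecular closure in a nearly aprotic medium), and facial selectivity at C10, which rests only on the methyl/chain size difference and is the least secure element.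

**Step 7**
Reactants: 13 octalin enal
Product: 14 dimethyl 2-[15-hydroxy-eudesm-3-en-7-yl]malonate lacking C12 and C13 (allylic alcohol; configuration as in 13)
Conditions: NaBH4, CeCl3·7H2O, MeOH, −40 °C
Reagents that add atoms: none
Why: Luche reduction should give 1,2-reduction of the enal to the primary allylic alcohol without conjugate reduction and without touching the methyl esters.

**Step 8**
Reactants: 14 allylic alcohol diester
Product: 15 malonic half ester (one CO2Me, one CO2H on C11; mixture of C11 epimers; ring configuration as in 13)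
Conditions: KOH (1.1 equiv), THF/H2O, 0 °C to rt; then 1 M HCl to pH 3
Reagents that add atoms: potassium hydroxide, [K+].[OH-]
Why: Monosaponification of a malonic diester should stop after one ester because the carboxylate deactivates its neighbour; the new C11 stereocentre is of no consequence, as it becomes planar in step 9.

**Step 9**
Reactants: 15 malonic half ester
Product: 17 methyl 2-[(2R,4aR,8aR)-8-(hydroxymethyl)-4a-methyl-1,2,3,4,4a,5,6,8a-octahydronaphthalen-2-yl]prop-2-enoate, via Mannich base 16 (not isolated)
Conditions: (CH2O)n (3 equiv), Et2NH (1.5 equiv), THF, reflux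
Reagents that add atoms: formaldehyde (as paraformaldehyde), C=O
Why: Decarboxylative Mannich methylenation: the half ester condenses with formaldehyde and diethylamine, and Mannich base 16 loses CO2 and the amine to give the α-methylene ester; no stereocentre is formed.

**Step 10**
Reactants: 18 4-(tert-butyldimethylsilyloxy)benzaldehyde; 19 methyl bis(2,2,2-trifluoroethyl)phosphonoacetate
Product: 21 methyl (2Z)-3-[4-(tert-butyldimethylsilyloxy)phenyl]prop-2-enoate, via potassium phosphonate carbanion 20 (not isolated)
Conditions: 19 (1.1 equiv), KN(SiMe3)2 (1.1 equiv), 18-crown-6, THF, −78 °C; then 18, −78 °C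
Reagents that add atoms: none
Why: Still–Gennari olefination: the electron-poor phosphonate with a dissociated potassium counter-ion makes elimination from the first-formed adduct fast, which should give the Z-cinnamate under kinetic control.

**Step 11**
Reactants: 21 methyl (2Z)-3-[4-(tert-butyldimethylsilyloxy)phenyl]prop-2-enoate
Product: 22 (2Z)-3-(4-hydroxyphenyl)prop-2-enoic acid
Conditions: LiOH·H2O (4 equiv), THF/MeOH/H2O, 0 °C to rt, dark; then 1 M HCl to pH 3
Reagents that add atoms: lithium hydroxide, [Li+].[OH-]
Why: Hydroxide saponifies the methyl ester and cleaves the aryl silyl ether at silicon; cold conditions and exclusion of light should keep the Z-alkene.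

**Step 12**
Reactants: 17 hydroxy acrylate; 22 (2Z)-3-(4-hydroxyphenyl)prop-2-enoic acid
Product: 24 methyl 2-[(2R,4aR,8aR)-8-({[(2Z)-3-(4-hydroxyphenyl)prop-2-enoyl]oxy}methyl)-4a-methyl-1,2,3,4,4a,5,6,8a-octahydronaphthalen-2-yl]prop-2-enoate (target), via alkoxyphosphonium salt 23 (not isolated)
Conditions: 22 (1.3 equiv), PPh3 (1.5 equiv), DIAD (1.5 equiv), THF, 0 °C to rt, dark
Reagents that add atoms: none
Why: Mitsunobu esterification: the primary allylic alcohol is activated as its alkoxyphosphonium salt and displaced at C15 by the carboxylate, which is far more acidic than the phenol and should react chemoselectively; the neutral conditions should leave the Z-alkene, the acrylate and the stereocentres untouched.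

**Compound list**
1 | hex-5-en-2-one | CC(=O)CCC=C | starting material
2 | [2-(1,3-dioxolan-2-yl)ethyl]triphenylphosphonium bromide | [Br-].C1COC(CC[P+](c2ccccc2)(c2ccccc2)c2ccccc2)O1 | starting material
3 | [2-(1,3-dioxolan-2-yl)ethylidene]triphenylphosphorane (ylide) | C1COC(CC=P(c2ccccc2)(c2ccccc2)c2ccccc2)O1 | intermediate
4 | 2-(3-methylhepta-2,6-dien-1-yl)-1,3-dioxolane (E/Z mixture at the trisubstituted alkene) | C=CCCC(C)=CCC1OCCO1 | intermediate
5 | (E)-but-2-enal (crotonaldehyde) | C/C=C/C=O | starting material
6 | (2E)-8-(1,3-dioxolan-2-yl)-6-methylocta-2,6-dienal (6E/6Z mixture) | O=C/C=C/CCC(C)=CCC1OCCO1 | intermediate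
7 | dimethyl malonate | COC(=O)CC(=O)OC | starting material
8 | dimethyl 2-[(3R)-8-(1,3-dioxolan-2-yl)-6-methyl-1-oxooct-6-en-3-yl]propanedioate (6E/6Z mixture) | O=CC[C@H](C(C(=O)OC)C(=O)OC)CCC(C)=CCC1OCCO1 | intermediate
9 | (triphenylphosphoranylidene)acetaldehyde | O=CC=P(c1ccccc1)(c1ccccc1)c1ccccc1 | starting material
10 | dimethyl 2-[(2E,5R)-10-(1,3-dioxolan-2-yl)-8-methyl-1-oxodeca-2,8-dien-5-yl]propanedioate (8E/8Z mixture) | O=C/C=C/C[C@H](C(C(=O)OC)C(=O)OC)CCC(C)=CCC1OCCO1 | intermediate
11 | dimethyl 2-[(2E,5R)-8-methyl-1,11-dioxoundeca-2,8-dien-5-yl]propanedioate (8E/8Z mixture) | O=C/C=C/C[C@H](C(C(=O)OC)C(=O)OC)CCC(C)=CCC=O | intermediate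
12 | aldol: trans-fused decalin with 3-hydroxy and 4-formyl groups, 10β-methyl, 5α-H, 7β-CH(CO2Me)2 (mixture at C3 and C4) | COC(=O)C(C(=O)OC)[C@@H]1CC[C@@]2(C)CCC(O)C(C=O)[C@@H]2C1 | intermediate
13 | octalin enal: 4-formyl-eudesm-3-ene core, 10β-methyl, 5α-H, 7β-CH(CO2Me)2 (configuration as in the target) | COC(=O)C(C(=O)OC)[C@@H]1CC[C@@]2(C)CCC=C(C=O)[C@@H]2C1 | intermediate
14 | allylic alcohol: as 13 with CH2OH on C4 | COC(=O)C(C(=O)OC)[C@@H]1CC[C@@]2(C)CCC=C(CO)[C@@H]2C1 | intermediate
15 | malonic half ester: as 14 with CH(CO2Me)(CO2H) on C7 (mixture of C11 epimers) | COC(=O)C(C(=O)O)[C@@H]1CC[C@@]2(C)CCC=C(CO)[C@@H]2C1 | intermediate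
16 | Mannich base: as 15 with CH2NEt2 on C11 | COC(=O)C(CN(CC)CC)(C(=O)O)[C@@H]1CC[C@@]2(C)CCC=C(CO)[C@@H]2C1 | intermediate
17 | methyl 2-[(2R,4aR,8aR)-8-(hydroxymethyl)-4a-methyl-1,2,3,4,4a,5,6,8a-octahydronaphthalen-2-yl]prop-2-enoate | C=C(C(=O)OC)[C@@H]1CC[C@@]2(C)CCC=C(CO)[C@@H]2C1 | intermediate
18 | 4-(tert-butyldimethylsilyloxy)benzaldehyde | CC(C)(C)[Si](C)(C)Oc1ccc(C=O)cc1 | starting material
19 | methyl bis(2,2,2-trifluoroethyl)phosphonoacetate | COC(=O)CP(=O)(OCC(F)(F)F)OCC(F)(F)F | starting material
20 | potassium salt of the carbanion of 19 | [K+].COC(=O)[CH-]P(=O)(OCC(F)(F)F)OCC(F)(F)F | intermediate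
21 | methyl (2Z)-3-[4-(tert-butyldimethylsilyloxy)phenyl]prop-2-enoate | COC(=O)/C=C\c1ccc(O[Si](C)(C)C(C)(C)C)cc1 | intermediate
22 | (2Z)-3-(4-hydroxyphenyl)prop-2-enoic acid | OC(=O)/C=C\c1ccc(O)cc1 | intermediate
23 | alkoxyphosphonium salt of 17 (C15–O–PPh3 cation) with the carboxylate of 22 | C=C(C(=O)OC)[C@@H]1CC[C@@]2(C)CCC=C(CO[P+](c3ccccc3)(c3ccccc3)c3ccccc3)[C@@H]2C1.[O-]C(=O)/C=C\c1ccc(O)cc1 | intermediate
24 | methyl 2-[(2R,4aR,8aR)-8-({[(2Z)-3-(4-hydroxyphenyl)prop-2-enoyl]oxy}methyl)-4a-methyl-1,2,3,4,4a,5,6,8a-octahydronaphthalen-2-yl]prop-2-enoate | C=C(C(=O)OC)[C@@H]1CC[C@@]2(C)CCC=C(COC(=O)/C=C\c3ccc(O)cc3)[C@@H]2C1 | target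

**Step count and risks**
Total step count: 12. Longest linear sequence: 10 (steps 1–9 and 12; steps 10 and 11 form the side branch).

Steps most likely to fail:

Step 6. The cascade may stop after ring B if the C4 radical or the iron enolate takes up hydrogen before it reaches the C3 aldehyde, and hydrogen-atom transfer may go partly to the enal. Weak facial discrimination at C10 would add the cis-fused epimer, which would have to be removed at 13; the fallback does not address this. The fallback separates the two bond formations and sets out from acetal 10, in which C3 is still protected. An iron-hydride Giese cyclisation (Fe(acac)3, PhSiH3, EtOH/ethylene glycol, 60 °C) closes ring B only and should give the cyclohexane aldehyde F1. Its single free aldehyde is converted regiospecifically into the trimethylsilyl enol ether F2 (Me3SiCl, Et3N, DMF, 80 °C). An intramolecular Mukaiyama aldol addition of F2 to its own dioxolane (Me3SiOTf cat., CH2Cl2, −78 °C) forms C3–C4 and gives the β-(2-hydroxyethoxy) aldehyde F3. DBU then eliminates ethylene glycol, and the route is rejoined at enal 13.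

Step 3. Iminium turnover may be slow and facial control incomplete with a β-alkyl enal, and partial retro-Michael reaction may erode the enantiomeric purity at C7, which no later step can repair. The fallback sets out from enal 6. Luche reduction gives the allylic alcohol F4, and methyl chloroformate/pyridine gives the allylic carbonate F5. Iridium-catalysed asymmetric allylic alkylation with 7 ([Ir(cod)Cl]2, chiral phosphoramidite ligand of the enantiomer that delivers R, THF) gives the branched vinyl malonate F6. Selective hydroboration of the vinyl group (9-BBN, then NaBO3·4H2O) gives the primary alcohol F7, and Dess–Martin oxidation returns to aldehyde 8.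

Step 12. The Z geometry may be lost through reversible conjugate addition of phosphine or phenoxide to the cinnamoyl unit, and the free phenol may be O-alkylated. The fallback sets out from alcohol 17 and aldehyde 18 and forms the Z-alkene on the substrate with the phenol protected. Carbodiimide esterification of 17 with (diphenoxyphosphoryl)acetic acid (EDC·HCl, DMAP cat., CH2Cl2) gives the phosphonoacetate F8. A Z-selective Horner–Wadsworth–Emmons olefination of F8 with 18 (NaH, THF, −78 °C) gives the silyl-protected ester F9. Buffered desilylation (Bu4NF, AcOH, THF, 0 °C) returns to target 24.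

**Further compounds**
F1 | step 6 | cyclohexane aldehyde: ring B only, C5 bearing CH2CHO, C10 bearing CH3 and the 2-(1,3-dioxolan-2-yl)ethyl arm, C7 bearing CH(CO2Me)2 (configuration as in 13) | COC(=O)C(C(=O)OC)[C@@H]1CC[C@@](C)(CCC2OCCO2)[C@H](CC=O)C1
F2 | step 6 | trimethylsilyl enol ether of F1 (E/Z mixture) | COC(=O)C(C(=O)OC)[C@@H]1CC[C@@](C)(CCC2OCCO2)[C@H](C=CO[Si](C)(C)C)C1
F3 | step 6 | β-(2-hydroxyethoxy) aldehyde: as aldol 12 with OCH2CH2OH on C3 (mixture at C3 and C4) | COC(=O)C(C(=O)OC)[C@@H]1CC[C@@]2(C)CCC(OCCO)C(C=O)[C@@H]2C1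
F4 | step 3 | (2E)-8-(1,3-dioxolan-2-yl)-6-methylocta-2,6-dien-1-ol | OC/C=C/CCC(C)=CCC1OCCO1
F5 | step 3 | (2E)-8-(1,3-dioxolan-2-yl)-6-methylocta-2,6-dien-1-yl methyl carbonate | COC(=O)OC/C=C/CCC(C)=CCC1OCCO1
F6 | step 3 | dimethyl 2-[(3R)-8-(1,3-dioxolan-2-yl)-6-methylocta-1,6-dien-3-yl]propanedioate | C=C[C@H](C(C(=O)OC)C(=O)OC)CCC(C)=CCC1OCCO1
F7 | step 3 | dimethyl 2-[(3R)-8-(1,3-dioxolan-2-yl)-1-hydroxy-6-methyloct-6-en-3-yl]propanedioate | OCC[C@H](C(C(=O)OC)C(=O)OC)CCC(C)=CCC1OCCO1
F8 | step 12 | (diphenoxyphosphoryl)acetate ester of 17 at C15 | C=C(C(=O)OC)[C@@H]1CC[C@@]2(C)CCC=C(COC(=O)CP(=O)(Oc3ccccc3)Oc3ccccc3)[C@@H]2C1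
F9 | step 12 | O-tert-butyldimethylsilyl ether of target 24 | C=C(C(=O)OC)[C@@H]1CC[C@@]2(C)CCC=C(COC(=O)/C=C\c3ccc(O[Si](C)(C)C(C)(C)C)cc3)[C@@H]2C1
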